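**Plan** (caryophyllane numbering: C1/C9 ring-fusion CH, C10 cyclobutane CH2, C11 CMe2, C4 the O/Me carbon, C5 the carbon bonded to benzylic C1′, C8 the methylidene carbon)
1. Retrosynthesis: the dihydropyran is cut at C4–O and C5–C1′ (retro hetero-Diels–Alder) to (+)-(1S,9R)-β-caryophyllene, benzaldehyde and diformylphloroglucinol. The nine-membered ring is then cut at C3–C4 (B-alkyl Suzuki), the C8–C9 bond by directed C–H alkenylation, and the cyclobutane at C1–C11 by a retro-Wolff ring contraction.
2. Enabling feature: C1 of the four-membered ring (C1–C9–C10–C11) carries the exocyclic carbon C2 and lies next to the quaternary C11. The cyclobutane is therefore the ring-contracted form of 2-diazo-5,5-dimethylcyclopentanone, whose carbonyl carbon is pushed out of the ring as C2.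
3. Helpers: the temporary five-membered ring, and C2 held as an 8-aminoquinoline amide (directing group), which is cleaved reductively in step 8.
4. Forward order: cyclobutane (ring contraction), C9 side chain, C1 vinyl arm, nine-membered ring by macrocyclisation, then the chroman in one three-component step.
5. Stereochemistry: C1 comes from catalyst-controlled ketene aminolysis; it is relayed cis to C9 by the amide and then inverted at C1 to the trans series. The E-alkene comes from syn-hydrozirconation. C4, C5 and C1′ arise in the suprafacial cycloaddition on the exposed alkene face.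

Key step: step 2

Assumption: the target contains the (1S,9R)-caryophyllane core, the antipode of the natural (−)-terpene, so the hydrocarbon must be made; its cycloaddition is taken to mirror that of the natural enantiomer.

**Step 1**
Reactants: 1 2,2-dimethylcyclopentan-1-one
Product: 3 2-diazo-5,5-dimethylcyclopentan-1-one, via trifluoroacetyl ketone 2 (not isolated)
Conditions: LiN(SiMe3)2, THF, −78 °C; CF3CO2CH2CF3; then 4-acetamidobenzenesulfonyl azide, Et3N, H2O (1 equiv), MeCN, rt
Reagents that add atoms: 4-acetamidobenzenesulfonyl azide, CC(=O)Nc1ccc(cc1)S(=O)(=O)N=[N+]=[N-]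
Why: The only enolisable α-position (the other α-carbon is quaternary) is trifluoroacetylated (Claisen condensation), and the activated 1,3-dicarbonyl undergoes detrifluoroacetylative Regitz-type diazo transfer, so the diazo group is placed regiospecifically.

**Step 2**
Reactants: 3 2-diazo-5,5-dimethylcyclopentan-1-one; 4 quinolin-8-amine
Product: 6 (1R)-2,2-dimethyl-N-(quinolin-8-yl)cyclobutane-1-carboxamide, via cyclobutylidene ketene 5 (not isolated)
Conditions: hν (254 nm), cinchonine or cinchonidine (10 mol %, alkaloid chosen for the 1R configuration of 6), 4 (3 equiv), THF, rt; recrystallisation to upgrade the ee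
Reagents that add atoms: none
Why: Irradiation expels N2 and the quaternary CMe2 carbon migrates in concert from the acyl carbon to the former diazo carbon (Wolff rearrangement), so the C1–C11 bond forms as the five-membered ring contracts to a cyclobutylidene ketene whose carbonyl carbon becomes C2. The closest known reaction type is the tandem photo-Wolff ring contraction/cinchona-alkaloid-catalysed enantioselective aminolysis of ketenes from cyclic α-diazo ketones. The four-membered ring closes by a 1,2-alkyl shift (ring contraction, not a Baldwin-type cyclisation), and the strain is paid for by loss of N2. The new stereocentre C1 is set under catalyst control, when the alkaloid-bound enol(ate) formed from the ketene and the amine is protonated on one face; the two pseudo-enantiomeric alkaloids would give opposite enantiomers. The step needs a single migrating carbon and no carbene leakage: the gem-dimethyl group leaves one diazo-transfer site and one migrating group, and the cyclic diazo ketone is locked s-Z, which favours concerted rearrangement over C–H insertion.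

**Step 3**
Reactants: 7 pent-3-yn-1-ol
Product: 9 (3E)-4-bromopent-3-en-1-ol, via alkenylzirconocene chloride 8 (not isolated)
Conditions: Cp2Zr(H)Cl (2.5 equiv), THF, rt to 40 °C; then N-bromosuccinimide, 0 °C
Reagents that add atoms: N-bromosuccinimide, BrN1C(=O)CCC1=O
Why: syn-Hydrozirconation with excess Cp2Zr(H)Cl equilibrates zirconium to the less hindered methyl-bearing alkyne carbon, and bromodezirconation with retention fixes the E geometry (Br cis to H).

**Step 4**
Reactants: 9 (3E)-4-bromopent-3-en-1-ol
Product: 10 (2E)-2-bromo-5-iodopent-2-ene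
Conditions: I2, PPh3, imidazole, CH2Cl2, 0 °C
Reagents that add atoms: iodine, II
Why: Appel iodination converts the primary alcohol into the iodide by SN2 displacement of the alkoxyphosphonium ion and leaves the alkenyl bromide untouched.

**Step 5**
Reactants: 10 (2E)-2-bromo-5-iodopent-2-ene
Product: 11 (5E)-6-bromohept-5-en-1-yne
Conditions: LiC≡CH·H2NCH2CH2NH2, DMSO, 0 °C to rt
Reagents that add atoms: lithium acetylide–ethylenediamine complex, [Li+].[C-]#C.NCCN
Why: SN2 alkylation of the acetylide at the unhindered primary iodide should outrun E2, and the alkenyl bromide does not react with the acetylide.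

**Step 6**
Reactants: 11 (5E)-6-bromohept-5-en-1-yne
Product: 13 (5E)-6-bromo-2-iodohepta-1,5-diene, via iodoalkenylborane 12 (not isolated)
Conditions: B-iodo-9-BBN, pentane, −20 to 0 °C; then AcOH
Reagents that add atoms: B-iodo-9-borabicyclo[3.3.1]nonane, IB1C2CCCC1CCC2
Why: syn-Iodoboration occurs only at the terminal alkyne with Markovnikov placement of iodine, and protodeboronation with acetic acid gives the 2-iodo-1-alkene.

**Step 7**
Reactants: 6 (1R)-2,2-dimethyl-N-(quinolin-8-yl)cyclobutane-1-carboxamide; 13 (5E)-6-bromo-2-iodohepta-1,5-diene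
Product: 14 (1R,4R)-4-[(5E)-6-bromohepta-1,5-dien-2-yl]-2,2-dimethyl-N-(quinolin-8-yl)cyclobutane-1-carboxamide
Conditions: Pd(OAc)2 (15 mol %), Ag2CO3 (1 equiv), t-BuOMe, 90 °C
Reagents that add atoms: none
Why: In this aminoquinoline-directed C(sp3)–H alkenylation the N,N-chelate forms a cis-fused palladacycle at the only β-C–H position (the ring CH2), and oxidative addition of the alkenyl iodide (divalent/tetravalent palladium cycle, the alkenyl bromide being far less reactive) followed by reductive elimination delivers the alkenyl group cis to the amide, which sets C9.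

**Step 8**
Reactants: 14 the cis amide
Product: 16 (1S,4R)-4-[(5E)-6-bromohepta-1,5-dien-2-yl]-2,2-dimethylcyclobutane-1-carbaldehyde, via cis-aldehyde 15 (not isolated)
Conditions: Cp2Zr(H)Cl (2.5 equiv), THF, rt; aqueous work-up; then K2CO3, MeOH, rt
Reagents that add atoms: none
Why: Hydride addition of Cp2Zr(H)Cl to the amide gives a zirconated hemiaminal that releases the aldehyde and the aminoquinoline on work-up (expected to be faster than hydrozirconation of the hindered 1,1-disubstituted alkene), and base-mediated enolisation then epimerises only C1 to the more stable trans-1,2-disubstituted cyclobutane.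

**Step 9**
Reactants: 16 the trans aldehyde
Product: 17 (2S,3R)-3-[(5E)-6-bromohepta-1,5-dien-2-yl]-2-ethenyl-1,1-dimethylcyclobutane
Conditions: Ph3PCH3Br, KOt-Bu, THF, 0 °C to rt
Reagents that add atoms: methyltriphenylphosphonium bromide, C[P+](c1ccccc1)(c1ccccc1)c1ccccc1.[Br-]
Why: Wittig methylenation of the aldehyde; the trans arrangement is the thermodynamic one, so the basic ylide cannot erode it.

**Step 10**
Reactants: 17 the vinyl cyclobutane
Product: 19 (1S,4E,9R)-4,11,11-trimethyl-8-methylidenebicyclo[7.2.0]undec-4-ene, via alkylborane 18 (not isolated)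
Conditions: Sia2BH (from BH3·THF and 2-methylbut-2-ene), THF, 0 °C; then PdCl2(dppf) (20 mol %), Ph3As, Cs2CO3, DMF–THF–H2O, 0.002 M (slow addition), 50 °C
Reagents that add atoms: none
Why: Disiamylborane hydroborates the monosubstituted vinyl group anti-Markovnikov in preference to the 1,1-disubstituted methylene and the bromoalkene, and the intramolecular B-alkyl Suzuki–Miyaura coupling at high dilution forms the C3–C4 bond with retention of the alkenyl bromide geometry, a closure that has precedent for E-cyclononenes.

**Step 11**
Reactants: 19 (+)-β-caryophyllene; 20 benzaldehyde; 21 2,4,6-trihydroxybenzene-1,3-dicarbaldehyde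
Product: 23 target meroterpenoid (1S,4S,5R,9R,1′S), via o-quinone methide 22 (not isolated)
Conditions: TsOH·H2O (5 mol %), H2O, 100 °C
Reagents that add atoms: none
Why: Knoevenagel condensation gives the o-quinone methide, which should undergo an inverse-electron-demand hetero-Diels–Alder reaction with the strained endocyclic E-alkene (not the methylidene); oxygen bonds to the more substituted C4, addition is suprafacial on the outer face of the major ring conformer (the face that peracids attack), and the orientation with H-5 under the heterodiene places phenyl cis to H-5.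

**Compound list**
1 | 2,2-dimethylcyclopentan-1-one | CC1(C)CCCC1=O | starting material
2 | 2,2-dimethyl-5-(trifluoroacetyl)cyclopentan-1-one (not isolated) | CC1(C)CCC(C(=O)C(F)(F)F)C1=O | intermediate
3 | 2-diazo-5,5-dimethylcyclopentan-1-one | CC1(C)CCC(=[N+]=[N-])C1=O | intermediate
4 | quinolin-8-amine | Nc1cccc2cccnc12 | starting material
5 | (2,2-dimethylcyclobutylidene)methanone, the ketene (not isolated) | CC1(C)CCC1=C=O | intermediate
6 | (1R)-2,2-dimethyl-N-(quinolin-8-yl)cyclobutane-1-carboxamide | O=C(Nc1cccc2cccnc12)[C@@H]1CCC1(C)C | intermediate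
7 | pent-3-yn-1-ol | CC#CCCO | starting material
8 | O-zirconated (E)-alkenylzirconocene chloride (not isolated) | C/C(=C\CCO[Zr](Cl)(C1C=CC=C1)C1C=CC=C1)[Zr](Cl)(C1C=CC=C1)C1C=CC=C1 | intermediate
9 | (3E)-4-bromopent-3-en-1-ol | C/C(Br)=C\CCO | intermediate
10 | (2E)-2-bromo-5-iodopent-2-ene | C/C(Br)=C\CCI | intermediate
11 | (5E)-6-bromohept-5-en-1-yne | C#CCC/C=C(\C)Br | intermediate
12 | 9-[(1Z,5E)-6-bromo-2-iodohepta-1,5-dien-1-yl]-9-borabicyclo[3.3.1]nonane (not isolated) | Br/C(C)=C/CC/C(I)=C/B1C2CCCC1CCC2 | intermediate
13 | (5E)-6-bromo-2-iodohepta-1,5-diene | C=C(I)CC/C=C(\C)Br | intermediate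
14 | (1R,4R)-4-[(5E)-6-bromohepta-1,5-dien-2-yl]-2,2-dimethyl-N-(quinolin-8-yl)cyclobutane-1-carboxamide | O=C(Nc1cccc2cccnc12)[C@@H]1[C@H](C(=C)CC/C=C(\C)Br)CC1(C)C | intermediate
15 | (1R,4R)-4-[(5E)-6-bromohepta-1,5-dien-2-yl]-2,2-dimethylcyclobutane-1-carbaldehyde, cis (not isolated) | O=C[C@@H]1[C@H](C(=C)CC/C=C(\C)Br)CC1(C)C | intermediate
16 | (1S,4R)-4-[(5E)-6-bromohepta-1,5-dien-2-yl]-2,2-dimethylcyclobutane-1-carbaldehyde, trans | O=C[C@H]1[C@H](C(=C)CC/C=C(\C)Br)CC1(C)C | intermediate
17 | (2S,3R)-3-[(5E)-6-bromohepta-1,5-dien-2-yl]-2-ethenyl-1,1-dimethylcyclobutane | C=C[C@H]1[C@H](C(=C)CC/C=C(\C)Br)CC1(C)C | intermediate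
18 | {2-[(1S,4R)-4-[(5E)-6-bromohepta-1,5-dien-2-yl]-2,2-dimethylcyclobutyl]ethyl}bis(3-methylbutan-2-yl)borane (not isolated) | CC(C)C(C)B(CC[C@H]1[C@H](C(=C)CC/C=C(\C)Br)CC1(C)C)C(C)C(C)C | intermediate
19 | (1S,4E,9R)-4,11,11-trimethyl-8-methylidenebicyclo[7.2.0]undec-4-ene, (+)-β-caryophyllene | C=C1CC/C=C(\C)CC[C@H]2[C@H]1CC2(C)C | intermediate
20 | benzaldehyde | O=Cc1ccccc1 | starting material
21 | 2,4,6-trihydroxybenzene-1,3-dicarbaldehyde (taken as commercial; otherwise one double Vilsmeier formylation from phloroglucinol) | O=Cc1c(O)cc(O)c(C=O)c1O | starting material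
22 | (E)-benzylidene o-quinone methide of 21 (not isolated) | O=C1C(=C\c2ccccc2)\C(O)=C(C=O)C(O)=C1C=O | intermediate
23 | target meroterpenoid CNP0253700.1 (caryophyllane numbering 1S,4S,5R,9R,1′S) | C=C1CC[C@@H]2[C@@H](c3ccccc3)c3c(O)c(C=O)c(O)c(C=O)c3O[C@@]2(C)CC[C@H]2[C@H]1CC2(C)C | target

**Totals**
Total steps: 11. Longest linear sequence: 9 (steps 3 to 11, from pent-3-yn-1-ol).

**Steps most likely to fail**
1. Step 10. Strain in the trans-fused E-cyclononene can divert the coupling to intermolecular oligomerisation or protodeboronation, and transmetalation from the hindered disiamylborane may be slow. Fallback: from 17 the same selective hydroboration followed by NaOH/H2O2 gives 2-[(1S,4R)-4-[(5E)-6-bromohepta-1,5-dien-2-yl]-2,2-dimethylcyclobutyl]ethan-1-ol F1. Treatment with I2/PPh3/imidazole gives (2S,3R)-3-[(5E)-6-bromohepta-1,5-dien-2-yl]-2-(2-iodoethyl)-1,1-dimethylcyclobutane F2. Zinc dust/LiCl in THF inserts only into the C(sp3)–I bond to give the alkylzinc iodide F3, which is added slowly to Pd(P(t-Bu)3)2 (intramolecular Negishi coupling onto the alkenyl bromide) and comes back at 19.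
2. Step 11. Poor discrimination between the ring conformers and between the two heterodiene orientations can give diastereomeric adducts, and the hot acid can rearrange the terpene. Fallback: from 20 and 21 with morpholine in ethanol the Mannich base 2,4,6-trihydroxy-5-[morpholin-4-yl(phenyl)methyl]benzene-1,3-dicarbaldehyde F4 is isolated. It is then heated with 19 in toluene at 80 °C, which releases 22 slowly without acid and comes back at 23.
3. Step 8. Competing hydrozirconation of the 1,1-disubstituted alkene or over-reduction can accompany cleavage of the secondary amide. Fallback: from 14, Boc2O/DMAP gives the N-Boc imide F5. NaOMe/MeOH cleaves the activated amide and epimerises C1, giving the trans methyl ester F6. DIBAL-H at −78 °C then comes back at 16.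

**Further compounds**
F1 | step 10 | 2-[(1S,4R)-4-[(5E)-6-bromohepta-1,5-dien-2-yl]-2,2-dimethylcyclobutyl]ethan-1-ol | OCC[C@H]1[C@H](C(=C)CC/C=C(\C)Br)CC1(C)C
F2 | step 10 | (2S,3R)-3-[(5E)-6-bromohepta-1,5-dien-2-yl]-2-(2-iodoethyl)-1,1-dimethylcyclobutane | ICC[C@H]1[C@H](C(=C)CC/C=C(\C)Br)CC1(C)C
F3 | step 10 | {2-[(1S,4R)-4-[(5E)-6-bromohepta-1,5-dien-2-yl]-2,2-dimethylcyclobutyl]ethyl}zinc iodide | I[Zn]CC[C@H]1[C@H](C(=C)CC/C=C(\C)Br)CC1(C)C
F4 | step 11 | 2,4,6-trihydroxy-5-[morpholin-4-yl(phenyl)methyl]benzene-1,3-dicarbaldehyde (racemic) | O=Cc1c(O)c(C(c2ccccc2)N2CCOCC2)c(O)c(C=O)c1O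
F5 | step 8 | tert-butyl N-{(1R,4R)-4-[(5E)-6-bromohepta-1,5-dien-2-yl]-2,2-dimethylcyclobutane-1-carbonyl}-N-(quinolin-8-yl)carbamate | CC(C)(C)OC(=O)N(c1cccc2cccnc12)C(=O)[C@@H]1[C@H](C(=C)CC/C=C(\C)Br)CC1(C)C
F6 | step 8 | methyl (1S,4R)-4-[(5E)-6-bromohepta-1,5-dien-2-yl]-2,2-dimethylcyclobutane-1-carboxylate | COC(=O)[C@H]1[C@H](C(=C)CC/C=C(\C)Br)CC1(C)C
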